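**Retrosynthetic overview**
- Ring B (the N-containing ring) is opened at the N2=C1 imine to an amino ketone whose N-nosyl form is the product of the key step. Ring B is therefore closed last (step 10).
- The strategy rests on ring A (the benzo ring of the isoquinoline; isoquinoline numbering, naphthalene atoms primed): C8a carries C1, its neighbour C4a carries C4, and its other neighbour C8 carries OMe. These are the ipso carbon, the one free ortho C–H and the blocked ortho position of a palladium–norbornene relay. Both C4–C4a and C1–C8a are cut in one step, back to an aryl iodide, an (S)-aziridine and a 1-ethoxyvinylstannane.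
- The aryl iodide comes from Br→I exchange on the product of a mono Suzuki–Miyaura coupling (C5–C1' axis) of symmetric 1,5-dibromo-2,4-dimethoxybenzene with a naphthyl pinacol boronate.
- The boronate comes from the naphthol of a Dötz benzannulation (second naphthalene ring, step 2) of the 2-bromoanisole-derived chromium carbene with propyne, via the triflate. The aziridine comes from L-alaninol.
- Ring order: ring A and the first naphthalene ring are bought, the second naphthalene ring is built in step 2, ring B in step 10.

Key step: step 8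

Remark on the chemistry: the target SMILES fixes only C3 (S) and leaves the C5–C1' axis open, so the axis is not controlled. The sulfonamide ketone, the amino ketone and the target are expected as pairs of atropo-diastereomers, to be separated at the end if a single axis is wanted.

**Route**

Step 1
Reactants: 1 2-bromoanisole
Product: 4 pentacarbonyl[methoxy(2-methoxyphenyl)methylidene]chromium, via 2-lithioanisole 2 (not isolated), via lithium acylchromate 3 (not isolated)
Conditions: n-BuLi, Et2O, −78 → 0 °C; Cr(CO)6, 0 °C → rt; then Me3OBF4, CH2Cl2, 0 °C → rt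
Reagents that add atoms: hexacarbonylchromium Cr(CO)6, O=C=[Cr](=C=O)(=C=O)(=C=O)(=C=O)=C=O; trimethyloxonium tetrafluoroborate Me3OBF4, C[O+](C)C.F[B-](F)(F)F
Why: Bromine–lithium exchange gives the aryllithium, which adds to a CO ligand of Cr(CO)6, and O-methylation of the acyl chromate gives the alkoxycarbene complex (standard Fischer carbene synthesis).

Step 2
Reactants: 4 pentacarbonyl[methoxy(2-methoxyphenyl)methylidene]chromium, 5 propyne
Product: 7 4,5-dimethoxy-2-methylnaphthalen-1-ol, via tricarbonylchromium naphthol complex 6 (not isolated)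
Conditions: propyne (3 equiv), THF, 50 °C, sealed tube; then air, rt
Reagents that add atoms: none
Why: Dötz benzannulation, in which alkyne insertion, CO insertion and electrocyclisation onto the free ortho position of the anisyl ring build the hydroxylated ring with the methyl group of the terminal alkyne next to the new OH and the aryl methoxy group at C5', and air then frees the naphthol from chromium.

Step 3
Reactants: 7 4,5-dimethoxy-2-methylnaphthalen-1-ol
Product: 8 4,5-dimethoxy-2-methylnaphthalen-1-yl trifluoromethanesulfonate
Conditions: Tf2O, pyridine, CH2Cl2, −20 → 0 °C (crude 7 used at once)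
Reagents that add atoms: trifluoromethanesulfonic anhydride, O=S(=O)(OS(=O)(=O)C(F)(F)F)C(F)(F)F
Why: O-sulfonylation of the naphthol with pyridine as base, done without delay because 4-methoxy-1-naphthols oxidise in air.

Step 4
Reactants: 8 4,5-dimethoxy-2-methylnaphthalen-1-yl trifluoromethanesulfonate
Product: 9 2-(4,5-dimethoxy-2-methylnaphthalen-1-yl)-4,4,5,5-tetramethyl-1,3,2-dioxaborolane
Conditions: B2pin2, Pd(OAc)2 (3 mol%), XPhos, KOAc, 1,4-dioxane, 100 °C
Reagents that add atoms: bis(pinacolato)diboron, CC1(C)OB(B2OC(C)(C)C(C)(C)O2)OC1(C)C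
Why: Miyaura borylation of the aryl triflate, with a bulky biarylphosphine chosen because the C–O bond is flanked by the 2'-methyl group and the peri position.

Step 5
Reactants: 9 2-(4,5-dimethoxy-2-methylnaphthalen-1-yl)-4,4,5,5-tetramethyl-1,3,2-dioxaborolane, 10 1,5-dibromo-2,4-dimethoxybenzene
Product: 11 1-(5-bromo-2,4-dimethoxyphenyl)-4,5-dimethoxy-2-methylnaphthalene
Conditions: 10 (3 equiv), Pd(OAc)2 (5 mol%), SPhos, K3PO4, toluene/H2O, 90 °C; excess 10 recovered
Reagents that add atoms: none
Why: Suzuki–Miyaura coupling in which the two C–Br bonds of the symmetric dibromide are equivalent, so an excess of the cheap dibromide should hold the reaction at the mono-coupled stage and form the C5–C1' bond.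

Step 6
Reactants: 11 1-(5-bromo-2,4-dimethoxyphenyl)-4,5-dimethoxy-2-methylnaphthalene
Product: 12 1-(5-iodo-2,4-dimethoxyphenyl)-4,5-dimethoxy-2-methylnaphthalene
Conditions: CuI (10 mol%), trans-N,N'-dimethylcyclohexane-1,2-diamine, NaI, 1,4-dioxane, 110 °C
Reagents that add atoms: sodium iodide, [Na+].[I-]
Why: Copper-catalysed aromatic Finkelstein exchange, driven by precipitation of NaBr from dioxane, supplies the C–I bond from which the relay of step 8 starts.

Step 7
Reactants: 13 L-alaninol ((S)-2-aminopropan-1-ol)
Product: 15 (S)-2-methyl-1-(2-nitrophenylsulfonyl)aziridine, via bis-nosyl alaninol 14 (not isolated)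
Conditions: 2-nitrobenzenesulfonyl chloride (2.2 equiv), pyridine, CH2Cl2, 0 °C → rt; then 2 M aq. KOH, rt
Reagents that add atoms: 2-nitrobenzenesulfonyl chloride, O=S(=O)(Cl)c1ccccc1[N+](=O)[O-]
Why: N,O-bis-sulfonylation followed by 3-exo-tet displacement of the primary nosylate by the sulfonamide anion closes the aziridine, and the stereocentre, which carries nitrogen and is not a reacting carbon, stays S.

Step 8
Reactants: 12 1-(5-iodo-2,4-dimethoxyphenyl)-4,5-dimethoxy-2-methylnaphthalene, 15 (S)-2-methyl-1-(2-nitrophenylsulfonyl)aziridine, 16 tributyl(1-ethoxyvinyl)stannane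
Product: 18 N-[(2S)-1-[2-acetyl-3,5-dimethoxy-6-(4,5-dimethoxy-2-methylnaphthalen-1-yl)phenyl]propan-2-yl]-2-nitrobenzenesulfonamide, via enol ether 17 (not isolated)
Conditions: 15 (2 equiv), 16 (1.5 equiv), Pd(OAc)2 (10 mol%), tri(2-furyl)phosphine (25 mol%), norbornene (2 equiv), Cs2CO3, MeCN, 80 °C; then 1 M HCl, THF, rt
Reagents that add atoms: water, O
Why: Proposed new method: oxidative addition of zerovalent palladium to the C–I bond of 12 (the future C8a) is followed by norbornene insertion and carbonate-assisted C–H palladation at the future C4a, and the resulting aryl–norbornyl palladacycle opens 15 at its CH2 carbon by SN2-type oxidative addition to tetravalent palladium; C(sp2)–C(sp3) reductive elimination then forms C4–C4a, the crowded arene expels norbornene, and the divalent arylpalladium is taken up by 16 in a Stille coupling that forms C1–C8a, after which dilute acid hydrolyses enol ether 17 to the acetyl group. The closest known reactions are Catellani ortho-alkylations of ortho-substituted aryl iodides with N-sulfonyl aziridines that end in a Heck or C–N coupling, and the Stille coupling of 16 with aryl halides as an acetyl equivalent; joining the two in one relay is the untested part. No ring is closed and no stereocentre is formed: C3 is the aziridine carbon that is not attacked, so its S configuration is carried through. Site selectivity rests on the C8 methoxy group, which leaves C4a–H as the only ortho C–H, and on attack at the unsubstituted aziridine carbon. The order of events rests on norbornene insertion being faster than transmetalation of the hindered α-alkoxyvinylstannane, and tri(2-furyl)phosphine with an excess of 16 is chosen so that Stille termination outruns C–N coupling of the sulfonamide anion to an indoline. The C5 naphthyl group next to C4a is the steric risk of the palladation.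

Step 9
Reactants: 18 N-[(2S)-1-[2-acetyl-3,5-dimethoxy-6-(4,5-dimethoxy-2-methylnaphthalen-1-yl)phenyl]propan-2-yl]-2-nitrobenzenesulfonamide
Product: 19 1-[2-[(2S)-2-aminopropyl]-4,6-dimethoxy-3-(4,5-dimethoxy-2-methylnaphthalen-1-yl)phenyl]ethan-1-one
Conditions: PhSH, K2CO3, MeCN/DMSO, 50 °C; crude 19 (with any 20 already formed) carried on
Reagents that add atoms: none
Why: Fukuyama deprotection, in which thiophenolate adds to the nitroarene (Meisenheimer adduct) and SO2 and the amine are released, with the ketone, the aryl ethers and C3 untouched.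

Step 10
Reactants: 19 1-[2-[(2S)-2-aminopropyl]-4,6-dimethoxy-3-(4,5-dimethoxy-2-methylnaphthalen-1-yl)phenyl]ethan-1-one
Product: 20 O-methylancistrocladinine, (3S)-6,8-dimethoxy-5-(4,5-dimethoxy-2-methylnaphthalen-1-yl)-1,3-dimethyl-3,4-dihydroisoquinoline
Conditions: AcOH (cat.), 4 Å MS, toluene, 60 °C
Reagents that add atoms: none
Why: Intramolecular imine condensation (6-exo-trig attack of the primary amine on the acetyl carbonyl, then loss of water) closes ring B as the conjugated cyclic ketimine without touching C3.

**Compound list**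
1 | 2-bromoanisole | COc1ccccc1Br | starting material
2 | 2-lithioanisole | COc1ccccc1[Li] | intermediate
3 | lithium pentacarbonyl[(2-methoxyphenyl)(oxido)methylidene]chromate | [Li+].COc1ccccc1C([O-])=[Cr](=C=O)(=C=O)(=C=O)(=C=O)=C=O | intermediate
4 | pentacarbonyl[methoxy(2-methoxyphenyl)methylidene]chromium | COC(c1ccccc1OC)=[Cr](=C=O)(=C=O)(=C=O)(=C=O)=C=O | intermediate
5 | propyne | CC#C | starting material
6 | tricarbonylchromium complex of naphthol 7 (Cr(CO)3 on the newly formed ring; written as its two parts) | COc1cc(C)c(O)c2cccc(OC)c12.O=C=[Cr](=C=O)=C=O | intermediate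
7 | 4,5-dimethoxy-2-methylnaphthalen-1-ol | COc1cc(C)c(O)c2cccc(OC)c12 | intermediate
8 | 4,5-dimethoxy-2-methylnaphthalen-1-yl trifluoromethanesulfonate | COc1cc(C)c(OS(=O)(=O)C(F)(F)F)c2cccc(OC)c12 | intermediate
9 | 2-(4,5-dimethoxy-2-methylnaphthalen-1-yl)-4,4,5,5-tetramethyl-1,3,2-dioxaborolane | COc1cc(C)c(B3OC(C)(C)C(C)(C)O3)c2cccc(OC)c12 | intermediate
10 | 1,5-dibromo-2,4-dimethoxybenzene | COc1cc(OC)c(Br)cc1Br | starting material
11 | 1-(5-bromo-2,4-dimethoxyphenyl)-4,5-dimethoxy-2-methylnaphthalene | COc1cc(OC)c(-c2c(C)cc(OC)c3c(OC)cccc23)cc1Br | intermediate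
12 | 1-(5-iodo-2,4-dimethoxyphenyl)-4,5-dimethoxy-2-methylnaphthalene | COc1cc(OC)c(-c2c(C)cc(OC)c3c(OC)cccc23)cc1I | intermediate
13 | L-alaninol, (S)-2-aminopropan-1-ol | C[C@H](N)CO | starting material
14 | (2S)-2-[(2-nitrophenyl)sulfonylamino]propyl 2-nitrobenzenesulfonate | C[C@H](NS(=O)(=O)c1ccccc1[N+](=O)[O-])COS(=O)(=O)c1ccccc1[N+](=O)[O-] | intermediate
15 | (S)-2-methyl-1-(2-nitrophenylsulfonyl)aziridine | C[C@H]1CN1S(=O)(=O)c1ccccc1[N+](=O)[O-] | intermediate
16 | tributyl(1-ethoxyvinyl)stannane | CCOC(=C)[Sn](CCCC)(CCCC)CCCC | starting material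
17 | N-[(2S)-1-[2-(1-ethoxyvinyl)-3,5-dimethoxy-6-(4,5-dimethoxy-2-methylnaphthalen-1-yl)phenyl]propan-2-yl]-2-nitrobenzenesulfonamide | CCOC(=C)c1c(OC)cc(OC)c(-c2c(C)cc(OC)c3c(OC)cccc23)c1C[C@H](C)NS(=O)(=O)c1ccccc1[N+](=O)[O-] | intermediate
18 | N-[(2S)-1-[2-acetyl-3,5-dimethoxy-6-(4,5-dimethoxy-2-methylnaphthalen-1-yl)phenyl]propan-2-yl]-2-nitrobenzenesulfonamide | CC(=O)c1c(OC)cc(OC)c(-c2c(C)cc(OC)c3c(OC)cccc23)c1C[C@H](C)NS(=O)(=O)c1ccccc1[N+](=O)[O-] | intermediate
19 | 1-[2-[(2S)-2-aminopropyl]-4,6-dimethoxy-3-(4,5-dimethoxy-2-methylnaphthalen-1-yl)phenyl]ethan-1-one | CC(=O)c1c(OC)cc(OC)c(-c2c(C)cc(OC)c3c(OC)cccc23)c1C[C@H](C)N | intermediate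
20 | O-methylancistrocladinine, (3S)-6,8-dimethoxy-5-(4,5-dimethoxy-2-methylnaphthalen-1-yl)-1,3-dimethyl-3,4-dihydroisoquinoline | COc1cc(OC)c(-c2c(C)cc(OC)c3c(OC)cccc23)c2c1C(C)=N[C@@H](C)C2 | target

**Step count**
Total: 10 steps. Longest linear sequence: 9 steps (steps 1–6, then 8–10); the aziridine branch is step 7.

**Steps most likely to fail**

1. Step 8 (proposed new method). Palladation at C4a–H, which is flanked by the twisted naphthyl group, or the oxidative addition of the aziridine may be too slow, so that the arylpalladium couples with the stannane before the relay or is trapped with norbornene. After the alkylation, the sulfonamide anion may bind palladium and reductively eliminate to an N-nosylindoline faster than the stannane transmetalates.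
Fallback, known chemistry throughout; it sets out from boronate 9 and comes back to the route at 20. Ring B is closed the classical way onto a side chain installed without C–H activation. Commercial 3,5-dimethoxyphenylmagnesium chloride opens commercial tert-butyl (S)-2-methylaziridine-1-carboxylate at its CH2 carbon (CuBr·SMe2 cat., THF, −30 °C) to give tert-butyl N-[(2S)-1-(3,5-dimethoxyphenyl)propan-2-yl]carbamate F1. TFA in CH2Cl2 with basic work-up frees (2S)-1-(3,5-dimethoxyphenyl)propan-2-amine F2, and Ac2O/Et3N gives N-[(2S)-1-(3,5-dimethoxyphenyl)propan-2-yl]acetamide F3. NBS in MeCN at 0 °C brominates the position ortho to the side chain and para to a methoxy group, giving N-[(2S)-1-(2-bromo-3,5-dimethoxyphenyl)propan-2-yl]acetamide F4. The demanding Suzuki–Miyaura coupling of F4 with 9 (Pd(OAc)2, SPhos, K3PO4, toluene/H2O, 100 °C) gives N-[(2S)-1-[2-(4,5-dimethoxy-2-methylnaphthalen-1-yl)-3,5-dimethoxyphenyl]propan-2-yl]acetamide F5. Bischler–Napieralski cyclisation (POCl3, MeCN, reflux) onto the free position between the CH2 group and a methoxy group then gives 20.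

2. Step 5. The hindered, electron-rich naphthylboronate may lose boron by protonolysis before it transmetalates, and a second coupling at the remaining C–Br bond is held back only by the excess of dibromide.
Fallback; it sets out from dibromide 10 and comes back at 11. The two halogen positions are told apart chemically instead of by stoichiometry. Mono bromine–lithium exchange on 10 (n-BuLi 1.0 equiv, THF, −78 °C) gives (5-bromo-2,4-dimethoxyphenyl)lithium F6, which iodine quenches to 1-bromo-5-iodo-2,4-dimethoxybenzene F7. The C–I bond of F7 is then coupled selectively with 9 under mild conditions (Pd(PPh3)4, K3PO4, DME/H2O, 80 °C) to give 11 without excess halide.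

3. Step 9. K2CO3 deprotonates the N–H of the nosylamide and the anion resists thiolate addition, so the cleavage may stall, and prolonged heating with thiolate invites attack at the aryl methyl ethers.
Fallback; it sets out from 18 and comes back at 20. The ring is closed before the sulfonyl group is removed. Acid-catalysed condensation of the sulfonamide N–H with the acetyl group (TsOH cat., toluene, reflux, water removal) gives (3S)-6,8-dimethoxy-5-(4,5-dimethoxy-2-methylnaphthalen-1-yl)-3-methyl-1-methylidene-2-(2-nitrophenylsulfonyl)-1,2,3,4-tetrahydroisoquinoline F8. F8 is a tertiary sulfonamide of the kind that thiophenol/K2CO3 in DMF cleaves readily at rt, and the enamine set free tautomerises to imine 20.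

**Further compounds**
F1 | step 8 | tert-butyl N-[(2S)-1-(3,5-dimethoxyphenyl)propan-2-yl]carbamate | COc1cc(OC)cc(C[C@H](C)NC(=O)OC(C)(C)C)c1
F2 | step 8 | (2S)-1-(3,5-dimethoxyphenyl)propan-2-amine | COc1cc(OC)cc(C[C@H](C)N)c1
F3 | step 8 | N-[(2S)-1-(3,5-dimethoxyphenyl)propan-2-yl]acetamide | COc1cc(OC)cc(C[C@H](C)NC(C)=O)c1
F4 | step 8 | N-[(2S)-1-(2-bromo-3,5-dimethoxyphenyl)propan-2-yl]acetamide | COc1cc(OC)c(Br)c(C[C@H](C)NC(C)=O)c1
F5 | step 8 | N-[(2S)-1-[2-(4,5-dimethoxy-2-methylnaphthalen-1-yl)-3,5-dimethoxyphenyl]propan-2-yl]acetamide | COc1cc(OC)c(-c2c(C)cc(OC)c3c(OC)cccc23)c(C[C@H](C)NC(C)=O)c1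
F6 | step 5 | (5-bromo-2,4-dimethoxyphenyl)lithium | COc1cc(OC)c([Li])cc1Br
F7 | step 5 | 1-bromo-5-iodo-2,4-dimethoxybenzene | COc1cc(OC)c(I)cc1Br
F8 | step 9 | (3S)-6,8-dimethoxy-5-(4,5-dimethoxy-2-methylnaphthalen-1-yl)-3-methyl-1-methylidene-2-(2-nitrophenylsulfonyl)-1,2,3,4-tetrahydroisoquinoline | C=C1N(S(=O)(=O)c2ccccc2[N+](=O)[O-])[C@@H](C)Cc2c(-c3c(C)cc(OC)c4c(OC)cccc34)c(OC)cc(OC)c21
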